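## Retrosynthetic overview

1. Target 21 comes from 18 via 20: fluoride desilylation of the phenol, and Pd-catalysed exchange of an aryl chloride (a placeholder para to the phenol oxygen of ring A) for allyl.
2. 18 comes from 14: the methyl group is a vinyl group cut down by one carbon (ozonolysis/NaBH4, tosylation, LiEt3BH).
3. 14 comes from 12, and this is the feature the strategy rests on: the bond between the carbinol carbon (C–OH carrying ring B, the 3,4-dimethoxyphenyl ring) and the neighbouring methine carbon carrying ring A (the allyl-hydroxy-methoxyphenyl ring). With methyl read as vinyl it is the C–C bond of a homoallylic alcohol, made by a tin–lithium-triggered [2,3]-Wittig–Still shift of a Z allyl α-stannylbenzyl ether, which sets both stereocentres.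
4. 12 comes from 11, 7, and 5 + 6: the Z alkene is made last by Lindlar reduction; tin is placed on the ring B benzylic carbon through an acetal/α-chloro ether; 5 comes from 4-chloro-2-methoxyphenol by iodination, silylation and Sonogashira coupling.
5. No ring is formed: rings A and B are bought as 4-chloro-2-methoxyphenol and veratraldehyde.

Key step: step 7

Remark 1: an acid-promoted O-alkylation with a Z-3-arylallyl electrophile would pass through an aryl-stabilised allyl cation and could scramble the alkene geometry, so the ether is assembled at the alkyne stage and semi-reduced afterwards.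

Remark 2 (assumption): the bis(oxazoline) antipode that leads to the (1S,2S) series is taken as (R,R), by analogy with what is recalled for benzyl Z-crotyl ethers, and is to be confirmed in a pilot run; both antipodes are accessible from valinol.

## Route

Step 1
Reactants: 1 4-chloro-2-methoxyphenol
Product: 2 4-chloro-2-iodo-6-methoxyphenol
Conditions: NIS, TsOH·H2O (cat.), MeCN, 0 °C → rt
Reagents that add atoms: N-iodosuccinimide, O=C1CCC(=O)N1I
Why: Electrophilic aromatic iodination; the free hydroxyl is the strongest director and its para position is blocked by chlorine, so iodine should enter the one open ortho position.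

Step 2
Reactants: 2 4-chloro-2-iodo-6-methoxyphenol
Product: 3 (4-chloro-2-iodo-6-methoxyphenoxy)triisopropylsilane
Conditions: TIPSOTf, 2,6-lutidine, CH2Cl2, 0 °C → rt
Reagents that add atoms: triisopropylsilyl trifluoromethanesulfonate, CC(C)[Si](OS(=O)(=O)C(F)(F)F)(C(C)C)C(C)C
Why: O-Silylation of a hindered phenol with the silyl triflate; the bulky silyl ether should withstand n-BuLi, hydride and Pd/base later and prevents benzofuran closure after the alkynylation.

Step 3
Reactants: 3 (4-chloro-2-iodo-6-methoxyphenoxy)triisopropylsilane; 4 propargyl alcohol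
Product: 5 3-[5-chloro-3-methoxy-2-(triisopropylsilyloxy)phenyl]prop-2-yn-1-ol
Conditions: PdCl2(PPh3)2 (cat.), CuI (cat.), Et3N, THF, rt → 45 °C
Reagents that add atoms: none
Why: Sonogashira coupling; zerovalent palladium inserts into the C–I bond far faster than into the C–Cl bond, so the chloride is kept as the later allyl handle.

Step 4
Reactants: 5 3-[5-chloro-3-methoxy-2-(triisopropylsilyloxy)phenyl]prop-2-yn-1-ol (two equivalents); 6 veratraldehyde (3,4-dimethoxybenzaldehyde)
Product: 7 veratraldehyde bis{3-[5-chloro-3-methoxy-2-(triisopropylsilyloxy)phenyl]prop-2-yn-1-yl} acetal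
Conditions: PPTS (cat.), toluene, reflux, Dean–Stark trap
Reagents that add atoms: none
Why: Acid-catalysed acetalisation driven by azeotropic removal of water; the alkyne, unlike a Z-arylallyl alcohol, has no geometry to lose under acid.

Step 5
Reactants: 7 veratraldehyde bis(3-arylprop-2-ynyl) acetal; 8 tributyltin hydride
Product: 11 racemic tributyl[(3,4-dimethoxyphenyl)({3-[5-chloro-3-methoxy-2-(triisopropylsilyloxy)phenyl]prop-2-yn-1-yl}oxy)methyl]stannane, via α-chloro ether 9 (not isolated), via tributylstannylmagnesium chloride 10 (not isolated)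
Conditions: (a) AcCl, SOCl2 (cat.), CH2Cl2, 0 °C → rt, evaporate; (b) 8, i-PrMgCl, Et2O, 0 °C; (c) add (b) to (a) in THF, −78 → 0 °C; aq. NH4Cl
Reagents that add atoms: none
Why: Acetal cleavage by acetyl chloride to the α-chloro ether followed by nucleophilic substitution with a stannylmagnesium reagent (the acetal/α-chloro ether route to α-alkoxystannanes) should place tin exactly on the ring B benzylic carbon without an unstable α-hydroxybenzylstannane; slow addition of one equivalent of 10 at −78 °C should spare the less electrophilic acetate by-product, which is recovered.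

Step 6
Reactants: 11 racemic propargyl α-stannylbenzyl ether
Product: 12 racemic tributyl[(3,4-dimethoxyphenyl)({(2Z)-3-[5-chloro-3-methoxy-2-(triisopropylsilyloxy)phenyl]prop-2-en-1-yl}oxy)methyl]stannane
Conditions: H2 (1 atm), Pd/CaCO3 poisoned with Pb(OAc)2 (Lindlar catalyst), quinoline, EtOAc, rt
Reagents that add atoms: none
Why: Lindlar semi-hydrogenation delivers both hydrogens to one face of the alkyne and should give the Z alkene after the ether bond is already in place, leaving the C–Sn, C–Cl and benzylic C–O bonds untouched.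

Step 7
Reactants: 12 racemic Z-3-arylallyl α-(tributylstannyl)-3,4-dimethoxybenzyl ether
Product: 14 (1S,2S)-2-[5-chloro-3-methoxy-2-(triisopropylsilyloxy)phenyl]-1-(3,4-dimethoxyphenyl)but-3-en-1-ol, via α-lithio ether 13 (not isolated)
Conditions: n-BuLi, 2,2'-(pentane-3,3-diyl)bis[(4R)-4-isopropyl-4,5-dihydrooxazole], toluene/Et2O, −78 °C; aq. NH4Cl at −78 °C
Reagents that add atoms: none
Why: n-BuLi attacks tin, releasing tetrabutylstannane and the α-oxy carbanion 13 on the ring B benzylic carbon only, so the acidic arylallylic CH2 is never deprotonated; 13 then undergoes the concerted suprafacial [2,3]-sigmatropic (Wittig–Still) shift through a five-membered envelope transition state in which the carbanion carbon bonds to the ring A-bearing alkene carbon while the allylic C–O bond breaks, and no ring is closed. The closest known reactions are the tin–lithium-triggered [2,3]-Wittig rearrangement of allyl α-stannylalkyl ethers and the bis(oxazoline)/alkyllithium-mediated enantioselective [2,3]-Wittig rearrangement of benzyl Z-allyl ethers. The relative configuration (syn, 1S*,2S*) should follow from the Z alkene reacting with the 3,4-dimethoxyphenyl group exo on the envelope, the arrangement that makes benzyl Z-allyl ethers syn-selective. The absolute configuration should be set by the bis(oxazoline) on lithium: the planarised benzylic organolithium is expected to epimerise faster than it rearranges, so both enantiomers of the racemic stannane are funnelled through the faster of the two ligand-bound transition states. The step needs attack of n-BuLi at tin only (aryl chloride, silyl ether and methyl ethers should be inert at −78 °C), [2,3] over [1,2] shift (favoured by the low temperature), and a cold quench so that the silyl group does not move from the phenol oxygen to the new alkoxide.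

Step 8
Reactants: 14 (1S,2S) homoallylic alcohol
Product: 16 (1S,2R)-2-[5-chloro-3-methoxy-2-(triisopropylsilyloxy)phenyl]-1-(3,4-dimethoxyphenyl)propane-1,3-diol, via ozonide 15 (not isolated)
Conditions: O3, CH2Cl2, −78 °C (Sudan Red 7B end point); then NaBH4, MeOH, −78 → 0 °C
Reagents that add atoms: ozone, [O-][O+]=O
Why: Ozonolysis with reductive work-up; the terminal alkene should react before the arenes when the ozone feed is stopped at the indicator end point, and hydride reduces the ozonide directly so the epimerisable α-aryl β-hydroxy aldehyde does not build up (the descriptor changes by priority only).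

Step 9
Reactants: 16 (1S,2R) 1,3-diol
Product: 17 (2R,3S)-2-[5-chloro-3-methoxy-2-(triisopropylsilyloxy)phenyl]-3-(3,4-dimethoxyphenyl)-3-hydroxypropyl 4-methylbenzenesulfonate
Conditions: TsCl, pyridine, CH2Cl2, 0 °C
Reagents that add atoms: p-toluenesulfonyl chloride, Cc1ccc(cc1)S(Cl)(=O)=O
Why: Selective sulfonylation; the primary hydroxyl should react much faster than the hindered secondary benzylic one.

Step 10
Reactants: 17 primary tosylate
Product: 18 (1S,2S)-2-[5-chloro-3-methoxy-2-(triisopropylsilyloxy)phenyl]-1-(3,4-dimethoxyphenyl)propan-1-ol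
Conditions: LiEt3BH, THF, 0 °C → rt
Reagents that add atoms: none
Why: SN2 displacement of the primary tosylate by hydride (Super-Hydride reduction) turns CH2OTs into the methyl group without touching either stereocentre, the aryl chloride or the aryl silyl ether.

Step 11
Reactants: 18 aryl chloride; 19 allylboronic acid pinacol ester
Product: 20 (1S,2S)-1-(3,4-dimethoxyphenyl)-2-[3-methoxy-5-(prop-2-en-1-yl)-2-(triisopropylsilyloxy)phenyl]propan-1-ol
Conditions: Pd(OAc)2 (cat.), XPhos (cat.), K3PO4, THF/H2O, 60 °C
Reagents that add atoms: none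
Why: Suzuki–Miyaura allylation; the bulky electron-rich biarylphosphine should allow oxidative addition into the unhindered electron-rich aryl chloride, and the unsubstituted allyl group raises no regiochemical question.

Step 12
Reactants: 20 allylated silyl ether
Product: 21 2-[(1S,2S)-1-(3,4-dimethoxyphenyl)-1-hydroxypropan-2-yl]-6-methoxy-4-(prop-2-en-1-yl)phenol (target)
Conditions: TBAF, AcOH, THF, 0 °C
Reagents that add atoms: none
Why: Fluoride-mediated desilylation of the aryl silyl ether under buffered conditions frees the phenol without acid, which could close the ortho-hydroxy benzylic alcohol to a dihydrobenzofuran.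

## Compound list

1 | 4-chloro-2-methoxyphenol | COc1cc(Cl)ccc1O | starting material
2 | 4-chloro-2-iodo-6-methoxyphenol | COc1cc(Cl)cc(I)c1O | intermediate
3 | (4-chloro-2-iodo-6-methoxyphenoxy)triisopropylsilane | COc1cc(Cl)cc(I)c1O[Si](C(C)C)(C(C)C)C(C)C | intermediate
4 | propargyl alcohol | C#CCO | starting material
5 | 3-[5-chloro-3-methoxy-2-(triisopropylsilyloxy)phenyl]prop-2-yn-1-ol | COc1cc(Cl)cc(C#CCO)c1O[Si](C(C)C)(C(C)C)C(C)C | intermediate
6 | veratraldehyde | COc1ccc(C=O)cc1OC | starting material
7 | veratraldehyde bis{3-[5-chloro-3-methoxy-2-(triisopropylsilyloxy)phenyl]prop-2-yn-1-yl} acetal | COc1ccc(C(OCC#Cc2cc(Cl)cc(OC)c2O[Si](C(C)C)(C(C)C)C(C)C)OCC#Cc2cc(Cl)cc(OC)c2O[Si](C(C)C)(C(C)C)C(C)C)cc1OC | intermediate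
8 | tributyltin hydride | CCCC[SnH](CCCC)CCCC | starting material
9 | racemic α-chloro-3,4-dimethoxybenzyl 3-arylprop-2-ynyl ether (not isolated) | COc1ccc(C(Cl)OCC#Cc2cc(Cl)cc(OC)c2O[Si](C(C)C)(C(C)C)C(C)C)cc1OC | intermediate
10 | tributylstannylmagnesium chloride (not isolated) | CCCC[Sn](CCCC)(CCCC)[Mg]Cl | intermediate
11 | racemic tributyl[(3,4-dimethoxyphenyl)({3-[5-chloro-3-methoxy-2-(triisopropylsilyloxy)phenyl]prop-2-yn-1-yl}oxy)methyl]stannane | COc1ccc(C(OCC#Cc2cc(Cl)cc(OC)c2O[Si](C(C)C)(C(C)C)C(C)C)[Sn](CCCC)(CCCC)CCCC)cc1OC | intermediate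
12 | racemic tributyl[(3,4-dimethoxyphenyl)({(2Z)-3-[5-chloro-3-methoxy-2-(triisopropylsilyloxy)phenyl]prop-2-en-1-yl}oxy)methyl]stannane | COc1ccc(C(OC/C=C\c2cc(Cl)cc(OC)c2O[Si](C(C)C)(C(C)C)C(C)C)[Sn](CCCC)(CCCC)CCCC)cc1OC | intermediate
13 | α-lithio-3,4-dimethoxybenzyl Z-3-arylallyl ether, ligand-bound (not isolated) | COc1ccc(C([Li])OC/C=C\c2cc(Cl)cc(OC)c2O[Si](C(C)C)(C(C)C)C(C)C)cc1OC | intermediate
14 | (1S,2S)-2-[5-chloro-3-methoxy-2-(triisopropylsilyloxy)phenyl]-1-(3,4-dimethoxyphenyl)but-3-en-1-ol | Clc1cc(OC)c(O[Si](C(C)C)(C(C)C)C(C)C)c([C@H](C=C)[C@H](O)c2ccc(OC)c(OC)c2)c1 | intermediate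
15 | secondary ozonide (3-substituted 1,2,4-trioxolane) of 14 (not isolated) | Clc1cc(OC)c(O[Si](C(C)C)(C(C)C)C(C)C)c([C@H](C2OOCO2)[C@H](O)c2ccc(OC)c(OC)c2)c1 | intermediate
16 | (1S,2R)-2-[5-chloro-3-methoxy-2-(triisopropylsilyloxy)phenyl]-1-(3,4-dimethoxyphenyl)propane-1,3-diol | Clc1cc(OC)c(O[Si](C(C)C)(C(C)C)C(C)C)c([C@H](CO)[C@H](O)c2ccc(OC)c(OC)c2)c1 | intermediate
17 | (2R,3S)-2-[5-chloro-3-methoxy-2-(triisopropylsilyloxy)phenyl]-3-(3,4-dimethoxyphenyl)-3-hydroxypropyl 4-methylbenzenesulfonate | Clc1cc(OC)c(O[Si](C(C)C)(C(C)C)C(C)C)c([C@H](COS(=O)(=O)c3ccc(C)cc3)[C@H](O)c2ccc(OC)c(OC)c2)c1 | intermediate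
18 | (1S,2S)-2-[5-chloro-3-methoxy-2-(triisopropylsilyloxy)phenyl]-1-(3,4-dimethoxyphenyl)propan-1-ol | Clc1cc(OC)c(O[Si](C(C)C)(C(C)C)C(C)C)c([C@H](C)[C@H](O)c2ccc(OC)c(OC)c2)c1 | intermediate
19 | allylboronic acid pinacol ester | C=CCB1OC(C)(C)C(C)(C)O1 | starting material
20 | (1S,2S)-1-(3,4-dimethoxyphenyl)-2-[3-methoxy-5-(prop-2-en-1-yl)-2-(triisopropylsilyloxy)phenyl]propan-1-ol | C=CCc1cc(OC)c(O[Si](C(C)C)(C(C)C)C(C)C)c([C@H](C)[C@H](O)c2ccc(OC)c(OC)c2)c1 | intermediate
21 | 2-[(1S,2S)-1-(3,4-dimethoxyphenyl)-1-hydroxypropan-2-yl]-6-methoxy-4-(prop-2-en-1-yl)phenol | C=CCc1cc(OC)c(O)c([C@H](C)[C@H](O)c2ccc(OC)c(OC)c2)c1 | target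

## Step count and risks

Total step count: 12. Longest linear sequence: 12 steps (from 1 to 21; veratraldehyde, tributyltin hydride and the allylboronate enter along the way).

The three steps most likely to fail:

**Step 7 (key step).** Facial discrimination by the ligand-bound lithium may be incomplete, because ligand control in this reaction class is only moderate, and syn selectivity may erode with the ortho-substituted aryl group on the alkene terminus. A modest enantiomeric excess should first be raised by crystallisation at diol 16. The fallback replaces asymmetric induction by resolution. Setting out from 12, the rearrangement is run without ligand (n-BuLi, THF, −78 °C) to give the racemic syn alcohol F1. Esterification with (R)-O-methylmandelic acid (DCC, DMAP, CH2Cl2) gives the (R)-O-methylmandelate of the (1S,2S) alcohol F2 and the (R)-O-methylmandelate of the (1R,2R) alcohol F3, which are separated by chromatography or crystallisation. Reductive cleavage of F2 with diisobutylaluminium hydride (i-Bu2AlH, CH2Cl2, −78 °C) returns to the route at 14.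

**Step 5.** Electron transfer from the stannyl anion to the α-chloro ether may cause reductive dimerisation, or the chloro ether may hydrolyse before substitution. The fallback forms the C–O bond instead of the C–Sn bond last. Setting out from 5, trichloroacetonitrile and DBU (cat.) in CH2Cl2 at 0 °C give the 3-arylprop-2-ynyl trichloroacetimidate F4. Setting out from 6 and 8, tributylstannyllithium F6 (from 8 and LDA, THF, 0 °C) is added to veratraldehyde at −78 °C to give, after a cold NH4Cl work-up, (3,4-dimethoxyphenyl)(tributylstannyl)methanol F5, which is used crude at once. Alkylation of F5 with F4 under TfOH (cat.) in cyclohexane/CH2Cl2 at −20 °C returns to the route at 11.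

**Step 10.** Hydride may act as a base, causing E2 loss of the tosylate toward the benzylic C–H, or the neighbouring alkoxide may close onto the tosylate to form an oxetane. The fallback replaces the anionic reduction by a radical one. Setting out from 17, NaI in acetone at reflux (Finkelstein exchange) gives (1S,2S)-2-[5-chloro-3-methoxy-2-(triisopropylsilyloxy)phenyl]-1-(3,4-dimethoxyphenyl)-3-iodopropan-1-ol F7. Radical dehalogenation with tributyltin hydride 8 and AIBN in toluene at 80 °C, at high stannane concentration to outrun a 1,2-aryl shift, returns to the route at 18.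

## Further compounds

F1 | step 7 | racemic syn alcohol, (1S,2S) and (1R,2R) forms of 14 | Clc1cc(OC)c(O[Si](C(C)C)(C(C)C)C(C)C)c([C@H](C=C)[C@H](O)c2ccc(OC)c(OC)c2)c1.Clc1cc(OC)c(O[Si](C(C)C)(C(C)C)C(C)C)c([C@@H](C=C)[C@@H](O)c2ccc(OC)c(OC)c2)c1
F2 | step 7 | (R)-O-methylmandelate of the (1S,2S) alcohol | Clc1cc(OC)c(O[Si](C(C)C)(C(C)C)C(C)C)c([C@H](C=C)[C@H](OC(=O)[C@H](OC)c3ccccc3)c2ccc(OC)c(OC)c2)c1
F3 | step 7 | (R)-O-methylmandelate of the (1R,2R) alcohol | Clc1cc(OC)c(O[Si](C(C)C)(C(C)C)C(C)C)c([C@@H](C=C)[C@@H](OC(=O)[C@H](OC)c3ccccc3)c2ccc(OC)c(OC)c2)c1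
F4 | step 5 | 3-[5-chloro-3-methoxy-2-(triisopropylsilyloxy)phenyl]prop-2-yn-1-yl 2,2,2-trichloroacetimidate | COc1cc(Cl)cc(C#CCOC(=N)C(Cl)(Cl)Cl)c1O[Si](C(C)C)(C(C)C)C(C)C
F5 | step 5 | racemic (3,4-dimethoxyphenyl)(tributylstannyl)methanol | COc1ccc(C(O)[Sn](CCCC)(CCCC)CCCC)cc1OC
F6 | step 5 | tributylstannyllithium | [Li][Sn](CCCC)(CCCC)CCCC
F7 | step 10 | (1S,2S)-2-[5-chloro-3-methoxy-2-(triisopropylsilyloxy)phenyl]-1-(3,4-dimethoxyphenyl)-3-iodopropan-1-ol | Clc1cc(OC)c(O[Si](C(C)C)(C(C)C)C(C)C)c([C@H](CI)[C@H](O)c2ccc(OC)c(OC)c2)c1
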